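Litres per mole: that is the unit of the number we want, and we reach it by objecting to easier numbers.

the same everywhere: starting material 0.54 M
- summer: reagent 2.5 equiv; run made earlier
- noon: reagent 4 equiv; run made earlier
- midnight: reagent 4.6 equiv; run made earlier
- delta: reagent 3.00 equiv; time 12 h
- beta: reagent 4.50 equiv; time 12 h

| run | time / h | starting material / % | mono adduct / % | tris adduct / % | bis adduct / % |
|---|---|---|---|---|---|
| summer | 2.50 | 0 | 0 | 8 | 88 |
| summer | 5.00 | 1 | 0 | 7 | 95 |
| summer | 8.00 | 1 | 0 | 7 | 93 |
| summer | 10.0 | 0 | 0 | 7 | 92 |
| summer | 12.0 | 0 | 0 | 8 | 92 |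
| noon | 2.50 | 0 | 0 | 21 | 78 |
| noon | 5.00 | 0 | 1 | 27 | 77 |
| noon | 8.00 | 3 | 0 | 22 | 76 |
| noon | 10.0 | 1 | 0 | 26 | 76 |
| noon | 12.0 | 0 | 0 | 23 | 76 |
| midnight | 1.00 | 3 | 1 | 30 | 72 |
| midnight | 2.00 | 0 | 1 | 26 | 71 |
| midnight | 3.00 | 0 | 0 | 30 | 73 |
| midnight | 6.00 | 0 | 0 | 28 | 70 |
| midnight | 12.0 | 4 | 0 | 28 | 71 |

(each reading ± 1.5 percentage points)

- the earlier runs were read with a standard deviation of 1.5 percentage points

1. which of these there is most of at the end, counted by the starting material in it, delta (mono adduct / starting material / bis adduct / tris adduct)
2. which of these there is most of at the end, counted by the starting material in it, beta (mono adduct / starting material / bis adduct / tris adduct)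
3. how much there is at the end of the one of these that leads, in percent of the starting material charged: delta
4. how much there is at the end of the one of these that leads, in percent of the starting material charged: beta

First guess: reagent beyond 2 equiv goes wholly into tris adduct. Summer should then hold 50.0% tris adduct, but it reads 8% at 12.0 h.

Perhaps that step is merely slow? Midnight reads 30% at 1.00 h and 28% at 12.0 h, a gap near the scatter of 1.5 points, so the mix stands still while still moving with the charge.

So we count what is left, not what was made. Let x be the tris share of tris plus bis adduct, e the equivalents charged and c the starting concentration. Then the fraction of bis adduct left is 1 − x, and free reagent is (e − 2 − x)c. If bis adduct and reagent balance against tris adduct, K = x/[(1 − x)(e − 2 − x)c] should not move with e.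

Means of the readings after the first give x = 7.23%, 24.3% and 28.2% for summer, noon and midnight. Hence K reads 0.338 L mol⁻¹, 0.339 L mol⁻¹ and 0.314 L mol⁻¹. Midnight stands 0.0250 L mol⁻¹ below noon, and we leave that gap to the scatter of 1.5 points in the readings of those two runs. We carry the mean, the balance constant (the equilibrium constant) K = 0.330 L mol⁻¹.

One doubt stays: these runs share one c, so the c in K is untested. Delta and beta stand at that same 0.54 M, though. Solving for x gives 13.4% in delta, so bis adduct leads at 86.6%. Beta gives 28.3%, so bis adduct leads at 71.7%.

The forecast put bis adduct at 86% in delta and bis adduct at 72% in beta, holding that “This points to an equilibrium, bis + reagent ⇌ tris, rather than a kinetic race.”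

At 12 h, delta holds bis adduct at 86.9% and tris adduct at 13.1%. Beta holds bis adduct at 72.3% and tris adduct at 27.7%.

    starting material + reagent → mono adduct (k = 4.99 L mol⁻¹ h⁻¹)
    reagent + mono adduct → bis adduct (k = 4.90 L mol⁻¹ h⁻¹)
    reagent + bis adduct ⇌ tris adduct (K = 0.320 L mol⁻¹, k = 5.91 L mol⁻¹ h⁻¹)

Our x stood at 13.4% for delta, whose tris adduct came out at 13.1%. The untested c now gets its trial. A neighbouring flask is delta charged at 0.22 M, with the same equivalents and time. Keeping K, the product Kc falls to 0.0726, and the same quadratic gives x = 6.37%. That neighbouring flask ends with bis adduct at 93.8% and tris adduct at 6.19%.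

(The readings are simulated with constants of no real substance, and the scatter is random.)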